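## The problem

Compound 17 is a sesquineolignan made of two trans-2-aryl-3-(hydroxymethyl)-2,3-dihydrobenzofurans joined head to tail. In unit 1 (O1, C2, C3, C3a, C4–C7, C7a, with C9 the hydroxymethyl carbon on C3) the guaiacyl ring A sits on C2 and the benzo ring B carries a methoxy group at C7. Ring B is also the aryl group on C2' of unit 2 (primed atoms), whose benzo ring C carries a methoxy group at C7' and the (E)-3-hydroxypropenyl chain at C5'. The four stereocentres (2R,3S,2'R,3'S) form two trans pairs. Within a pair one centre can direct the other, but the flat ring B insulates the pairs from each other, so absolute configuration has to be introduced twice by a reagent. Both benzylic C–O bonds (C2–O1 and C2'–O1') stand para to an oxygen and ionize under acid, the free ring A phenol opens the way to a quinone methide under base, and the cinnamyl alcohol excludes hydrogenolysis, strong acid and strong oxidants late in the route. The enabling feature occurs in both units: C3 (C3') carries only the aryl carbon C3a (C3a') and an oxygenated methylene C9 (C9'), and C3a is ortho to the ether oxygen, whose other ortho position bears the methoxy group. This is the pattern left when an aryl radical at C3a closes 5-exo onto the vinyl group of an aryl 1-arylallyl ether and the new primary radical is captured by oxygen, and the iodo/oxygen/methoxy arrangement it requires is that of 5-iodovanillin.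

## Retrosynthesis

**End game.** Target 17 is traced to diol 16, in which the allylic alcohol is still a methyl (E)-cinnamate and the ring A phenol a pivalate; one hydride reduction removes both acyl groups. Diol 16 comes from bis(alkoxyamine) 15 by reductive N–O cleavage. No skeletal bond is cut here. The ordering is chosen so that the acidic zinc step meets the robust ester and not the ionizable cinnamyl alcohol, and the free phenol appears only in the last step.

**Unit 1 (key disconnection).** In 15 the bonds C3–C3a and C9–O are cut: ring B becomes an aryl iodide, C3/C9 a vinyl group, and the oxygen on C9 comes from TEMPO 9. The precursor is the (R)-1-arylallyl ether 14. The neighbouring cuts (O1–C2 or C2–C3) would need a preformed C3 stereocentre or a tethered carbenium ion. The C3–C3a cut leaves an ether that catalytic asymmetric allylic substitution can make, and 14 has one ring and one stereocentre fewer than 15. The forward reaction must close 5-exo faster than the aryl radical is intercepted, and C2 must place C9 trans to ring A.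

**Ether 14.** Cutting O1–C2 gives iodophenol 12 and the achiral linear carbonate 4. An iridium-catalysed allylic etherification is preferred to SN2 or Mitsunobu displacement on a secondary benzylic allylic alcohol, because it delivers the branched regioisomer and the absolute configuration in one step from an achiral electrophile. It has to accept an aryloxide flanked by iodine and methoxy and leave the aryl iodide untouched. Because 12 is already chiral, the minor enantiomer carried from unit 2 ends up as a diastereomer of 14 and can be removed.

**Iodophenol 12.** The C–I bond is cut back to phenol 11, and 11 to pivalate 10. The iodine of ring B cannot be present while unit 2 is closed, since two aryl iodides would compete. It is therefore introduced afterwards, ortho to the liberated hydroxyl, the only position that this group activates. The C9' oxygen stays as its TEMPO ether, which serves as the protecting group until step 11.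

**Unit 2.** The same two cuts are applied to 10: C3'–C3a'/C9'–O leads to ether 8 and TEMPO 9, and O1'–C2' leads to iodophenol 6 and carbonate 4. Ring B before iodination is identical with ring A, so one carbonate serves twice and the route is a two-fold iteration of etherification and cyclization.

**Building blocks.** Carbonate 4 comes from commercial coniferyl aldehyde 1 through pivalate 2 and alcohol 3. Iodophenol 6 comes from 5-iodovanillin 5 by Wittig olefination, which installs the future side chain as an ester that is inert to every later step.

## Roads not taken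

**Alternative 1:** The cut is O1'–C2' of unit 2. The (S)-1,2-diarylpropane A2 is oxidized with Ag2O at its ring B iodophenol; the benzylic carbon acquires quinone methide character and is captured by the ortho-hydroxyl of ring C to give A1. Its merits are that the single centre C3' sets C2' into the thermodynamically preferred trans arrangement, C9' carries its oxygen from the start, no tin and no N–O cleavage are needed, and A1 already holds the ortho-iodophenol for a second unit. Its weak points are that A2 must first be made enantioenriched at a centre between two benzylic positions, which costs an auxiliary or a separate asymmetric step. The oxidized intermediate can also tautomerize to a stilbene instead of cyclizing. The method delivers only unit 2, so unit 1 needs either a second diarylpropane with its own stereocentre or a different ring construction. In relative stereocontrol this road is at least as good as the chosen one, since trans is a thermodynamic sink while the 1,2-induction in steps 6 and 10 is kinetic. The chosen plan sets against this a catalytic origin of absolute configuration from achiral partners and one two-step cycle that builds both units from the same carbonate.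

**Alternative 2:** The cut is C3'–C3a', seen through a flavanone. PhI(OAc)2 and H2SO4 in trimethyl orthoformate convert the (R)-flavanone A4, whose 2-aryl group is ring B of a finished unit 1, into the trans methyl ester A3 by 1,2-shift of the aryl carbon C4a and contraction of the pyranone. The ring contraction is a known reaction type, and C3' ends up alpha to an ester, so a cis isomer could be equilibrated by base. That is a real advantage over the chosen plan, where C3 and C3' are fixed once formed. Against it, a strongly acidic oxidizing medium meets the complete unit 1 with its ionizable C2–O1 bond and electron-rich ring B. Flavanones also racemize by reversible opening to the chalcone. The bromide and ester of A3 still have to be turned into the propenol chain and the hydroxymethyl group, so several steps follow the key step. The chosen plan offers neutral radical conditions, no late oxidant, and a side chain that is already in place.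

**Alternative 3:** The cut is C2–C3 of unit 1. In A6 ring B carries an arylacetyl thiazolidinethione at C3a and, on O1, a mixed methyl acetal of the ring A aldehyde. TiCl4 and i-Pr2NEt form the chlorotitanium enolate and ionize the acetal, and the enolate carbon attacks the carbenium carbon to give A5. This road forms C2–C3 and both stereocentres of unit 1 in one auxiliary-controlled event, and the acyl thiazolidinethione is reduced directly to the hydroxymethyl group. In predictability of absolute and relative configuration it is probably better than two separate events. Its weak points are structural. The acetal can ionize the other way, losing the aryloxide (the better leaving group) and severing the tether. The closure is 5-endo with respect to the C2=O1 cation. A mixed aryl methyl acetal of an electron-rich benzaldehyde is hard to prepare and keep. A stoichiometric auxiliary and a bromide still to be elaborated add steps. The chosen plan has a precursor assembled in one catalytic step and a ring closure (5-exo) that is kinetically favoured.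

Key step: step 10

Assumption: ligand L denotes (Ra,Rc,Rc)-O,O'-(1,1'-binaphthyl-2,2'-diyl) N,N-bis(1-phenylethyl)phosphoramidite. It is taken to deliver the (R)-configured branched ethers 8 and 14; if the sense of induction proves opposite, the enantiomeric ligand is used in steps 5 and 9.

## Route

Step 1
Reactants: 1 coniferyl aldehyde [(E)-3-(4-hydroxy-3-methoxyphenyl)prop-2-enal]
Product: 2 (E)-3-(3-methoxy-4-pivaloyloxyphenyl)prop-2-enal
Conditions: PivCl, Et3N, DMAP (cat.), CH2Cl2, 0 °C to rt
Reagents that add atoms: pivaloyl chloride, CC(C)(C)C(=O)Cl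
Why: DMAP-catalysed O-acylation of the phenol; the pivalate lowers the donor strength of the para oxygen in all later benzylic intermediates and is too hindered for acyl transfer to the aryloxides used later.

Step 2
Reactants: 2 (E)-3-(3-methoxy-4-pivaloyloxyphenyl)prop-2-enal
Product: 3 (E)-3-(3-methoxy-4-pivaloyloxyphenyl)prop-2-en-1-ol
Conditions: NaBH4, CeCl3·7H2O, MeOH, −20 to 0 °C
Reagents that add atoms: none
Why: Luche reduction delivers hydride 1,2 to the enal; the hindered aryl pivalate should survive these cold, near-neutral conditions.

Step 3
Reactants: 3 (E)-3-(3-methoxy-4-pivaloyloxyphenyl)prop-2-en-1-ol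
Product: 4 tert-butyl (E)-3-(3-methoxy-4-pivaloyloxyphenyl)allyl carbonate
Conditions: Boc2O, DMAP (cat.), CH2Cl2, 0 °C to rt
Reagents that add atoms: di-tert-butyl dicarbonate, CC(C)(C)OC(=O)OC(=O)OC(C)(C)C
Why: DMAP-catalysed tert-butoxycarbonylation of the primary allylic alcohol; the tert-butyl carbonate is preferred to a methyl carbonate because the tert-butoxide released in steps 5 and 9 is too hindered to attack the aryl pivalate.

Step 4
Reactants: 5 5-iodovanillin (4-hydroxy-3-iodo-5-methoxybenzaldehyde)
Product: 6 methyl (E)-3-(4-hydroxy-3-iodo-5-methoxyphenyl)acrylate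
Conditions: Ph3P=CHCO2Me, toluene, 80 °C
Reagents that add atoms: methyl (triphenylphosphoranylidene)acetate, COC(=O)C=P(c1ccccc1)(c1ccccc1)c1ccccc1
Why: Wittig olefination with a stabilised ylide gives the (E)-cinnamate and tolerates the free phenol; removing the aldehyde makes the ring C aryloxide a better nucleophile for step 5.

Step 5
Reactants: 6 methyl (E)-3-(4-hydroxy-3-iodo-5-methoxyphenyl)acrylate; 4 tert-butyl (E)-3-(3-methoxy-4-pivaloyloxyphenyl)allyl carbonate
Product: 8 methyl (E)-3-{3-iodo-5-methoxy-4-[(R)-1-(3-methoxy-4-pivaloyloxyphenyl)allyloxy]phenyl}acrylate, via lithium phenoxide of the iodoferulate 7 (not isolated)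
Conditions: LiN(SiMe3)2, THF, 0 °C; then 4, [Ir(cod)Cl]2 (2 mol%), L (4 mol%), THF, 50 °C
Reagents that add atoms: none
Why: Iridium-catalysed asymmetric allylic etherification: the aryloxide attacks the substituted terminus of the allyl ligand on the cyclometalated iridium–phosphoramidite complex, giving the branched ether. The ligand sets the new centre C2' (R), and the aryl iodide is inert to this catalyst.

Step 6
Reactants: 8 methyl (E)-3-{3-iodo-5-methoxy-4-[(R)-1-(3-methoxy-4-pivaloyloxyphenyl)allyloxy]phenyl}acrylate; 9 TEMPO
Product: 10 methyl (E)-3-[(2R,3S)-7-methoxy-2-(3-methoxy-4-pivaloyloxyphenyl)-3-{[(2,2,6,6-tetramethylpiperidin-1-yl)oxy]methyl}-2,3-dihydrobenzofuran-5-yl]acrylate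
Conditions: Bu3SnH (added in portions), TEMPO, benzene, 70 °C
Reagents that add atoms: TEMPO (compound 9), CC1(C)CCCC(C)(C)N1[O]
Why: Tin hydride/TEMPO oxygenative aryl radical cyclization, the same reaction type as step 10: iodine abstraction at ring C, 5-exo-trig closure onto the vinyl group, and coupling of the primary radical with TEMPO. C2' directs the new centre C3' trans (3'S) through a transition state with ring B pseudo-equatorial; the cinnamate is only an intermolecular acceptor and should not compete.

Step 7
Reactants: 10 methyl (E)-3-[(2R,3S)-7-methoxy-2-(3-methoxy-4-pivaloyloxyphenyl)-3-{[(2,2,6,6-tetramethylpiperidin-1-yl)oxy]methyl}-2,3-dihydrobenzofuran-5-yl]acrylate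
Product: 11 methyl (E)-3-[(2R,3S)-2-(4-hydroxy-3-methoxyphenyl)-7-methoxy-3-{[(2,2,6,6-tetramethylpiperidin-1-yl)oxy]methyl}-2,3-dihydrobenzofuran-5-yl]acrylate
Conditions: K2CO3 (0.5 equiv), MeOH/THF, rt
Reagents that add atoms: none
Why: Base-mediated methanolysis (transesterification) of the aryl ester; exchange at the methyl cinnamate is degenerate and the primary alkoxyamine is inert, so only the ring B phenol is freed.

Step 8
Reactants: 11 methyl (E)-3-[(2R,3S)-2-(4-hydroxy-3-methoxyphenyl)-7-methoxy-3-{[(2,2,6,6-tetramethylpiperidin-1-yl)oxy]methyl}-2,3-dihydrobenzofuran-5-yl]acrylate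
Product: 12 methyl (E)-3-[(2R,3S)-2-(4-hydroxy-3-iodo-5-methoxyphenyl)-7-methoxy-3-{[(2,2,6,6-tetramethylpiperidin-1-yl)oxy]methyl}-2,3-dihydrobenzofuran-5-yl]acrylate
Conditions: NIS, MeCN, 0 °C to rt
Reagents that add atoms: N-iodosuccinimide, O=C1CCC(=O)N1I
Why: Electrophilic aromatic iodination directed by the free hydroxyl to its only open ortho position (para is blocked), the regiochemistry that turns vanillin into 5-iodovanillin; ring C has no free phenol and is deactivated by the acrylate.

Step 9
Reactants: 12 methyl (E)-3-[(2R,3S)-2-(4-hydroxy-3-iodo-5-methoxyphenyl)-7-methoxy-3-{[(2,2,6,6-tetramethylpiperidin-1-yl)oxy]methyl}-2,3-dihydrobenzofuran-5-yl]acrylate; 4 tert-butyl (E)-3-(3-methoxy-4-pivaloyloxyphenyl)allyl carbonate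
Product: 14 methyl (E)-3-[(2R,3S)-2-{3-iodo-5-methoxy-4-[(R)-1-(3-methoxy-4-pivaloyloxyphenyl)allyloxy]phenyl}-7-methoxy-3-{[(2,2,6,6-tetramethylpiperidin-1-yl)oxy]methyl}-2,3-dihydrobenzofuran-5-yl]acrylate, via lithium phenoxide of the iodophenol 13 (not isolated)
Conditions: LiN(SiMe3)2, THF, 0 °C; then 4 (1.5 equiv), [Ir(cod)Cl]2 (2 mol%), L (4 mol%), THF, 50 °C
Reagents that add atoms: none
Why: Second iridium-catalysed branched-selective allylic etherification; the ligand sets C2 (R). The centres of unit 2 are remote from the reacting oxygen, so no matched or mismatched bias is expected, and material of the wrong hand carried from step 5 becomes a separable diastereomer.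

Step 10
Reactants: 14 methyl (E)-3-[(2R,3S)-2-{3-iodo-5-methoxy-4-[(R)-1-(3-methoxy-4-pivaloyloxyphenyl)allyloxy]phenyl}-7-methoxy-3-{[(2,2,6,6-tetramethylpiperidin-1-yl)oxy]methyl}-2,3-dihydrobenzofuran-5-yl]acrylate; 9 TEMPO
Product: 15 methyl (E)-3-[(2R,3S)-7-methoxy-2-[(2R,3S)-7-methoxy-2-(3-methoxy-4-pivaloyloxyphenyl)-3-{[(2,2,6,6-tetramethylpiperidin-1-yl)oxy]methyl}-2,3-dihydrobenzofuran-5-yl]-3-{[(2,2,6,6-tetramethylpiperidin-1-yl)oxy]methyl}-2,3-dihydrobenzofuran-5-yl]acrylate
Conditions: Bu3SnH (added in portions), TEMPO, benzene, 70 °C
Reagents that add atoms: TEMPO (compound 9), CC1(C)CCCC(C)(C)N1[O]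
Why: TEMPO abstracts hydrogen from Bu3SnH, the stannyl radical removes iodine from C3a of ring B, the aryl sigma radical adds to the internal vinyl carbon to form C3–C3a, and the primary C9 radical couples with TEMPO to the alkoxyamine. The closest known reaction type is the tin hydride/TEMPO oxygenative cyclization of 2-haloaryl allyl ethers and N-allyl-2-haloanilines to 3-(aminooxymethyl)dihydrobenzofurans and indolines. The dihydrofuran ring of unit 1 closes in the 5-exo-trig mode; 6-endo closure is not competitive for ortho-allyloxyaryl radicals. The new centre C3 is controlled by C2 (1,2-induction): in the 5-exo transition state ring A takes the pseudo-equatorial position and the developing C9 methylene points away from it, so the trans (2R,3S) ring should result, while C2 is untouched because no bond to it is broken. The step needs ring closure to outrun bimolecular capture of the aryl radical by TEMPO or tin hydride; the iodine sits directly beside the allyloxy oxygen, and this unimolecular closure is among the fastest radical cyclizations known. The ether must also survive 70 °C: both ortho positions of ring B are substituted, so no Claisen rearrangement is open, and the ring A pivalate tempers ionization of the doubly activated C2–O1 bond. The cinnamate of ring C and the C9' alkoxyamine are spectators, the latter because primary alkoxyamines do not homolyse at this temperature.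

Step 11
Reactants: 15 bis(alkoxyamine) from step 10
Product: 16 methyl (E)-3-[(2R,3S)-3-(hydroxymethyl)-2-[(2R,3S)-3-(hydroxymethyl)-7-methoxy-2-(3-methoxy-4-pivaloyloxyphenyl)-2,3-dihydrobenzofuran-5-yl]-7-methoxy-2,3-dihydrobenzofuran-5-yl]acrylate
Conditions: Zn, AcOH/THF/H2O (3:1:1), 60 °C
Reagents that add atoms: none
Why: Dissolving-metal reduction of both N–O bonds by zinc in aqueous acetic acid frees C9–OH and C9'–OH; the cinnamate, the pivalate and the four stereocentres should not be affected.

Step 12
Reactants: 16 diol from step 11
Product: 17 (E)-3-[(2R,3S)-3-(hydroxymethyl)-2-[(2R,3S)-2-(4-hydroxy-3-methoxyphenyl)-3-(hydroxymethyl)-7-methoxy-2,3-dihydrobenzofuran-5-yl]-7-methoxy-2,3-dihydrobenzofuran-5-yl]prop-2-en-1-ol (target)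
Conditions: i-Bu2AlH (excess), THF, −78 to 0 °C; aq. potassium sodium tartrate
Reagents that add atoms: none
Why: Hydride reduction with excess i-Bu2AlH converts the cinnamate into the (E)-allylic alcohol (1,2-reduction) and cleaves the aryl pivalate in the same operation, so the target is reached without acid or strong base.

## Compound list

1 | coniferyl aldehyde, (E)-3-(4-hydroxy-3-methoxyphenyl)prop-2-enal | COc1cc(/C=C/C=O)ccc1O | starting material
2 | (E)-3-(3-methoxy-4-pivaloyloxyphenyl)prop-2-enal | COc1cc(/C=C/C=O)ccc1OC(=O)C(C)(C)C | intermediate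
3 | (E)-3-(3-methoxy-4-pivaloyloxyphenyl)prop-2-en-1-ol | COc1cc(/C=C/CO)ccc1OC(=O)C(C)(C)C | intermediate
4 | tert-butyl (E)-3-(3-methoxy-4-pivaloyloxyphenyl)allyl carbonate | COc1cc(/C=C/COC(=O)OC(C)(C)C)ccc1OC(=O)C(C)(C)C | intermediate
5 | 5-iodovanillin | COc1cc(C=O)cc(I)c1O | starting material
6 | methyl (E)-3-(4-hydroxy-3-iodo-5-methoxyphenyl)acrylate | COc1cc(/C=C/C(=O)OC)cc(I)c1O | intermediate
7 | lithium 2-iodo-6-methoxy-4-[(E)-3-methoxy-3-oxoprop-1-enyl]phenoxide | COc1cc(/C=C/C(=O)OC)cc(I)c1[O-].[Li+] | intermediate (not isolated)
8 | (R)-1-arylallyl ether of 6: methyl (E)-3-{3-iodo-5-methoxy-4-[(R)-1-(3-methoxy-4-pivaloyloxyphenyl)allyloxy]phenyl}acrylate | COc1cc([C@@H](C=C)Oc2c(OC)cc(/C=C/C(=O)OC)cc2I)ccc1OC(=O)C(C)(C)C | intermediate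
9 | TEMPO, (2,2,6,6-tetramethylpiperidin-1-yl)oxyl | CC1(C)CCCC(C)(C)N1[O] | starting material
10 | unit 2 alkoxyamine (2'R,3'S, trans; ring B pivalate; methyl cinnamate) | COc1cc([C@@H]2Oc3c(OC)cc(/C=C/C(=O)OC)cc3[C@H]2CON4C(C)(C)CCCC4(C)C)ccc1OC(=O)C(C)(C)C | intermediate
11 | unit 2 alkoxyamine with free ring B phenol | COc1cc([C@@H]2Oc3c(OC)cc(/C=C/C(=O)OC)cc3[C@H]2CON4C(C)(C)CCCC4(C)C)ccc1O | intermediate
12 | unit 2 alkoxyamine with ring B as 4-hydroxy-3-iodo-5-methoxyphenyl | COc1cc([C@@H]2Oc3c(OC)cc(/C=C/C(=O)OC)cc3[C@H]2CON4C(C)(C)CCCC4(C)C)cc(I)c1O | intermediate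
13 | lithium phenoxide of 12 | COc1cc([C@@H]2Oc3c(OC)cc(/C=C/C(=O)OC)cc3[C@H]2CON4C(C)(C)CCCC4(C)C)cc(I)c1[O-].[Li+] | intermediate (not isolated)
14 | (R)-1-(3-methoxy-4-pivaloyloxyphenyl)allyl ether of 12 (key-step precursor) | COc1cc([C@@H](C=C)Oc2c(OC)cc([C@@H]3Oc4c(OC)cc(/C=C/C(=O)OC)cc4[C@H]3CON5C(C)(C)CCCC5(C)C)cc2I)ccc1OC(=O)C(C)(C)C | intermediate
15 | trans,trans bis(dihydrobenzofuran) with C9 and C9' as TEMPO alkoxyamines (2R,3S,2'R,3'S; ring A pivalate; methyl cinnamate) | COc1cc([C@@H]2Oc3c(OC)cc([C@@H]4Oc5c(OC)cc(/C=C/C(=O)OC)cc5[C@H]4CON6C(C)(C)CCCC6(C)C)cc3[C@H]2CON7C(C)(C)CCCC7(C)C)ccc1OC(=O)C(C)(C)C | intermediate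
16 | C9,C9' diol (2R,3S,2'R,3'S; ring A pivalate; methyl cinnamate) | COc1cc([C@@H]2Oc3c(OC)cc([C@@H]4Oc5c(OC)cc(/C=C/C(=O)OC)cc5[C@H]4CO)cc3[C@H]2CO)ccc1OC(=O)C(C)(C)C | intermediate
17 | CNP0250921.1 (2R,3S,2'R,3'S) | COc1cc([C@@H]2Oc3c(OC)cc([C@@H]4Oc5c(OC)cc(/C=C/CO)cc5[C@H]4CO)cc3[C@H]2CO)ccc1O | target

## Step count and least certain steps

Total: 12 steps. Longest linear sequence: 11 steps (steps 1–3 and 5–12 from coniferyl aldehyde 1); the branch from 5-iodovanillin 5 is 9 steps (steps 4–12).

**Step 10 (key step; step 6 shares the concern).** The most likely failure is poor facial selectivity at C3. The 1,2-induction from C2 is kinetic, and nothing in 15 allows later correction. A second failure mode is capture of the aryl radical by TEMPO or tin hydride before ring closure.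
Fallback: it sets out from 15 (as the C3 epimer mixture) and returns at 16. mCPBA in CH2Cl2 at 0 °C oxidizes both alkoxyamines through N-oxidation and Cope-type elimination to the dialdehyde F1. In F1, C3 and C3' are alpha to formyl groups, so a catalytic amine base (DBU, CH2Cl2, rt) can equilibrate them to the more stable trans arrangement. Ring opening by elimination of O1 should be slow, because the C2–O1 bond lies in the ring plane, orthogonal to the enolate pi system. NaBH4 in MeOH/THF at 0 °C then reduces both aldehydes to 16. This detour also replaces step 11.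

**Step 9 (step 5 shares the concern).** The most likely failure is slow attack of the doubly ortho-substituted aryloxide on the iridium allyl complex. Formation of the linear ether and re-ionization of the branched product would then gain ground, with loss of regio- and enantiopurity.
Fallback: it sets out from 4 and 12 and returns at 14. Carbonate 4 is converted by iridium-catalysed allylic hydroxylation ([Ir(cod)Cl]2, the enantiomer of L, aqueous KHCO3) into (S)-1-(3-methoxy-4-pivaloyloxyphenyl)prop-2-en-1-ol F2. The small oxygen nucleophile lies well inside the scope of the catalyst. F2 is joined to 12 by Mitsunobu etherification (PPh3, DIAD, toluene, 0 °C) with inversion to give 14. The same detour with 6 in place of 12 gives 8. Its own weakness is competing SN2' attack.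

**Step 12.** The most likely failure is incomplete cleavage of the hindered aryl pivalate, or retention of the polar tetraol on aluminium residues, when four functions are addressed by one reagent.
Fallback: it sets out from 16 and returns at 17. Methanolysis (K2CO3, MeOH, rt) removes the pivalate first and gives the phenolic diol ester F3. F3 is then reduced at the ester alone with a smaller excess of i-Bu2AlH to give 17.

## Further compounds

F1 | step 10 | methyl (E)-3-[(2R,3R)-3-formyl-2-[(2R,3R)-3-formyl-7-methoxy-2-(3-methoxy-4-pivaloyloxyphenyl)-2,3-dihydrobenzofuran-5-yl]-7-methoxy-2,3-dihydrobenzofuran-5-yl]acrylate (trans at both rings) | COc1cc([C@@H]2Oc3c(OC)cc([C@@H]4Oc5c(OC)cc(/C=C/C(=O)OC)cc5[C@H]4C=O)cc3[C@H]2C=O)ccc1OC(=O)C(C)(C)C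
F2 | step 9 | (S)-1-(3-methoxy-4-pivaloyloxyphenyl)prop-2-en-1-ol | COc1cc([C@H](C=C)O)ccc1OC(=O)C(C)(C)C
F3 | step 12 | methyl (E)-3-[(2R,3S)-3-(hydroxymethyl)-2-[(2R,3S)-2-(4-hydroxy-3-methoxyphenyl)-3-(hydroxymethyl)-7-methoxy-2,3-dihydrobenzofuran-5-yl]-7-methoxy-2,3-dihydrobenzofuran-5-yl]acrylate | COc1cc([C@@H]2Oc3c(OC)cc([C@@H]4Oc5c(OC)cc(/C=C/C(=O)OC)cc5[C@H]4CO)cc3[C@H]2CO)ccc1O
A1 | alternative 1 | [(2R,3S)-5-formyl-2-(4-hydroxy-3-iodo-5-methoxyphenyl)-7-methoxy-2,3-dihydrobenzofuran-3-yl]methyl pivalate | Oc1c(OC)cc(cc1I)[C@@H]1Oc2c(OC)cc(C=O)cc2[C@H]1COC(=O)C(C)(C)C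
A2 | alternative 1 | (S)-2-(5-formyl-2-hydroxy-3-methoxyphenyl)-3-(4-hydroxy-3-iodo-5-methoxyphenyl)propyl pivalate | COc1cc(C[C@H](COC(=O)C(C)(C)C)c2cc(C=O)cc(OC)c2O)cc(I)c1O
A3 | alternative 2 | methyl (2R,3R)-2-[(2R,3S)-3-(acetoxymethyl)-2-(4-acetoxy-3-methoxyphenyl)-7-methoxy-2,3-dihydrobenzofuran-5-yl]-5-bromo-7-methoxy-2,3-dihydrobenzofuran-3-carboxylate (trans at both rings) | COc1cc([C@@H]2Oc3c(OC)cc([C@@H]4Oc5c(OC)cc(Br)cc5[C@H]4C(=O)OC)cc3[C@H]2COC(C)=O)ccc1OC(C)=O
A4 | alternative 2 | (R)-2-[(2R,3S)-3-(acetoxymethyl)-2-(4-acetoxy-3-methoxyphenyl)-7-methoxy-2,3-dihydrobenzofuran-5-yl]-6-bromo-8-methoxychroman-4-one | COc1cc([C@@H]2Oc3c(OC)cc([C@H]4CC(=O)c5cc(Br)cc(OC)c5O4)cc3[C@H]2COC(C)=O)ccc1OC(C)=O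
A5 | alternative 3 | trans,trans bis(dihydrobenzofuran) with C3 as the N-acyl (S)-4-isopropylthiazolidine-2-thione (ring A TBS ether, C9' pivalate, C5' bromide) | COc1cc([C@@H]2Oc3c(OC)cc([C@@H]4Oc5c(OC)cc(Br)cc5[C@H]4COC(=O)C(C)(C)C)cc3[C@H]2C(=O)N6[C@@H](C(C)C)CSC6=S)ccc1O[Si](C)(C)C(C)(C)C
A6 | alternative 3 | ring B arylacetyl (S)-4-isopropylthiazolidine-2-thione whose O1 carries the methyl acetal of the ring A aldehyde (acetal carbon as epimer mixture; ring A TBS ether, C9' pivalate, C5' bromide) | COc1cc(C(OC)Oc2c(OC)cc([C@@H]3Oc4c(OC)cc(Br)cc4[C@H]3COC(=O)C(C)(C)C)cc2CC(=O)N5[C@@H](C(C)C)CSC5=S)ccc1O[Si](C)(C)C(C)(C)C
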